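You have two numbers to find and a choice that follows from them, and one integrated rate gives you both.

| flask | starting material | gas | remark | time |
|---|---|---|---|---|
| Friday's | 0.27 M | 33 mM (held) | run made earlier |  |
| Wednesday's | 1.1 M | 33 mM (held) | run made earlier |  |
| cedar | 0.80 M | 33 mM (held) |  | 5.0 d |
| larch | 0.20 M | 33 mM (held) |  | 2.5 d |

- Friday's (time / h: product / %): 2.50: 1.6; 6.00: 3.6; 12.0: 8.6; 20.0: 16.6; 25.0: 20.2; 30.0: 24.7; 40.0: 32.0
- Wednesday's (time / h: product / %): 3.00: 1.4; 5.00: 2.6; 8.00: 3.7; 12.0: 4.3; 20.0: 8.3; 30.0: 12.0; 40.0: 16.4

(readings scatter by 0.5 percentage points)

- at the start none of the gas is in solution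

* the flask that ends with the higher amount of product, in percent of the starting material charged, or "neither" when 2 percentage points or less lies between them (cedar / larch / neither)
* final product, as a percentage of the starting material charged, in cedar
* final product, as a percentage of the starting material charged, in larch

- **Start-up, the first rung.** No gas is in solution at the start, yet Wednesday's flask makes 5.13 mM/h of product up to 3.00 h and 4.51 mM/h up to 40.0 h, so I reckon without a delay.
- **Pace.** Friday's flask, charged 4.07 times thinner, averages 2.16 mM/h over the same hours, so Wednesday's flask runs twice as fast on that much more material.
- **My choice of rate.** A pace that flattens as the charge grows suggests a ceiling: first order in a thin flask, zero order in a full one, which is a saturation rate law. Integrated, it reads: bend × ln(charged / left) + (charged − left) = ceiling × time.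
- **Constants.** The last readings of the two runs give a bend of 0.455 M, the amount of starting material at which the pace is half the ceiling, and with it a ceiling of 6.55 mM/h.
- **Halving time.** Put half the charge as what is left, and the time to get there is (bend × ln(2) + charge / 2) / ceiling.
- **The two flasks.** Larch needs 2.64 d and gets 2.5 d, so it stops just short. Cedar needs 4.55 d and gets 5.0 d, so it runs past.
- **My numbers.** Stepping from the halfway point at the pace there gives 48.0% for larch and 54.1% for cedar. Cedar leads by 6.1 percentage points, more than the margin of 2 points, so I say cedar.
- **The forecast.** It says neither, with 51% (46% to 56%) for cedar and 50% (45% to 56%) for larch: “the two flasks essentially tie”. My reckoning differs from it on the choice.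

The hidden scheme:

    starting material + coupling partner → product, rate k1*[starting material]*[coupling partner]^0.5 (k = 0.0804 /M^0.5/h)
    gas ⇌ coupling partner, rate k2*(csat - [coupling partner]) (kL = 0.148 /h)

The flask gives cedar: cedar, with my reckoned halving time of 4.55 d, ends at 55.6%, and larch, with my reckoned 2.64 d, ends at 48.6%, a gap of 7.0 points. I use the same bend of 0.455 M on a neighbour of larch charged with 0.50 M and given the same 2.5 d. Its halving time comes to 3.60 d, well beyond that time, and stepping back from the halfway point gives 37.7%. That neighbour ends with 62% of its starting material left and 38.1% as product.

The runs are simulated for an exercise.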